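**Assumptions.** (S)-(+)-Linalool (coriandrol) of high enantiomeric purity is taken as commercially available. Positional numbers used throughout: ring carbons C1–C10 with C1, C2 = CH2–CH2; C3 = CH(OH); C4 = C(CH3)=; C5 = =CH; C6 = CH–O(lactone); C7 = ring-fusion CH; C8 = CH–O(tigloyl); C9 = CH2; C10 = C(CH3)(OH); C11 = lactone α-carbon; C12 = lactone C=O; C13 = exocyclic CH2; C14, C15 = methyls on C10, C4. On this numbering the target is 3S,6R,7S,8R,10S, 4Z, with an (E)-2-methylbut-2-enoate (tiglate).

## The problem

Target 22 is a ten-membered carbocycle (C1–C10) whose only ring olefin, C4=C5, is trisubstituted and Z. It is cis-fused at C6–C7 to an α-methylene-γ-butyrolactone (O6, C12, C11, C13) and carries a tiglate on O8. The ring has to be closed against medium-ring strain while the Z olefin, flanked by allylic oxygens at C3 and C6 (trans to each other across the ring), is kept from isomerizing. Of the five stereocentres, C6–C7–C8 are contiguous (lactone O and C11 cis; O8 trans to C11), C10 is a tertiary carbinol 1,3 to C8, and C3 is remote. C8 can control C7 and, through the ring fusion, C6; C3 and C10 must come from reagent control or the chiral pool. Fragile groups are the exocyclic enoate (Michael acceptor), the tiglate (a second ester that must be kept from hydride and from lactone chemistry), the tertiary C10 and allylic C3 alcohols, and any (Z)-4-hydroxy-2-enal, which isomerizes or dehydrates to a furan. The feature that opens the route is twofold. C6 is the lactone carbinol and C7 is the γ-carbon of the C13–C11(C12)–C7 allyl unit, so C6–C7 plus O6–C12 is the retron of an aldehyde 2-(alkoxycarbonyl)allylation. And O3–C3–C4=C5–C6 is the skeleton of a 2,5-dihydrofuran-2-ol, so the Z olefin and the C6 aldehyde can be stored together in a five-membered lactol.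

## Retrosynthesis

**22 ⇐ 21.** Only the O10–Si bond is cut. C10 is kept as a tertiary silyl ether to the end because it is inert in every step and needs no differentiation from the other hydroxyls.

**21 ⇐ 18 (key).** Cut C6–C7 and O6–C12 and, read backwards, re-close O3 onto C6 to give lactol 18. In the forward sense one operation opens the lactol to hydroxy-enal 19, closes the carbocycle to hydroxy ester 20 and closes the lactone. Against the neighbouring cuts: C4=C5 would demand a ten-membered metathesis to a trisubstituted olefin; C3–C4 or C7–C8 closure would create a carbinol under ring control only. This cut creates C6 and C7 under control of C8 and of a closed transition state. Precursor 18 has one small ring and three stereocentres (C3, C8, C10), each set independently; the product has two new rings and two more stereocentres. The forward step must give syn addition, attack anti to O8, and ring closure rather than oligomers.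

**18 ⇐ 17 ⇐ 16 ⇐ 14 ⇐ 12 ⇐ 11.** The allyl bromide arm is grown from γ-hydroxy ynoate 11: C13–Br, then C11–C13 (from stannane 15), then O8–acyl (tiglic acid 13), then C11–I/C7–H. The tiglate goes on before the ring is closed. It then serves as the non-chelating group at C8 in the key step, and the three hydroxyls never need to be told apart.

**11 ⇐ 10 + 4; 10 ⇐ 9 ⇐ 8.** Cut C7–C8: reagent-controlled alkynylation of aldehyde 10 with methyl propiolate 4 sets C8 and brings C7, C11, C12. The C8 aldehyde comes from the vinyl group of 8 by anti-Markovnikov hydration and oxidation, so no protecting group is spent on C8.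

**8 ⇐ 6 ⇐ 5 ⇐ 3 + 4.** The silyl lactol 8 is the half-reduced butenolide 6. The butenolide ring is made by syn-addition of a methyl group (C15) across ynoate 5, which fixes the Z geometry for good. C3 is set in the alkynylation of aldehyde 3 with 4, which brings C4, C5, C6.

**3 ⇐ 2 ⇐ 1.** Cutting the prenyl olefin of silylated linalool gives 3. (S)-Linalool 1 supplies C1, C2, C3, C8, C9, C10, C14 and the C10 stereocentre.

## Roads not taken

**Alternative 1:** (the most obvious) cut C4=C5, the only ring olefin, and close diene A1 by ring-closing metathesis. The forward step must form a trisubstituted olefin in a ten-membered ring from a 1,1-disubstituted olefin and a vinyl group that both sit next to oxygenated stereocentres. That is the slowest class of metathesis partners, and dimerization competes. The exocyclic enoate of A1 is a third olefin and would have to be masked. A1 also needs all five stereocentres and the lactone in place beforehand, so the ring closure adds no stereochemical value. The chosen step closes the ring and sets two centres at once.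

**Alternative 2:** cut C2–C3 and restore C5–C10: anionic oxy-Cope ring expansion of cis-divinylcyclohexanol A2 to Z-cyclodecenone A3, then methyl addition at C10. A chair transition state with the C5 alkenyl group equatorial and the C10 vinyl group axial would give the Z olefin and, from an (E)-enol ether, 3S. The idea is attractive because the C6–C8 triad sits on a six-membered ring. But A2 has five stereocentres, with the vinyl group to be delivered cis to three substituents against sterics. The lactone carbons must be carried masked through strong base. C10 is left to an uncontrolled addition to a medium-ring ketone. The run-up is estimated to be longer than the whole chosen route.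

**Alternative 3:** cut C3–C4 and close vinyl iodide–aldehyde A4 by nickel/chromium-mediated coupling. The lactone core would first be made by an intermolecular allylation. The ring closure would then create only C3, under ring-conformational control that cannot be predicted, and A4 needs a (Z)-iodoalkene next to the lactone carbinol. The chosen plan sets C3 by catalyst before any ring exists and uses the ring closure for the centres that C8 can control.

Key step: step 14

## Route

**Step 1**
Reactants: 1 (S)-linalool
Product: 2 (S)-linalool triethylsilyl ether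
Conditions: Et3SiOTf, 2,6-lutidine, CH2Cl2, −78 to 0 °C
Reagents that add atoms: triethylsilyl triflate, CC[Si](CC)(CC)OS(=O)(=O)C(F)(F)F
Why: Silyl triflate silylation of a tertiary allylic alcohol; the ether stops C10–OH from forming a lactol with the C3 aldehyde made next.

**Step 2**
Reactants: 2 (S)-linalool triethylsilyl ether
Product: 3 (4S)-4-methyl-4-(triethylsilyloxy)hex-5-enal
Conditions: O3, CH2Cl2/MeOH, Sudan red end-point, −78 °C; Me2S
Reagents that add atoms: ozone, [O-][O+]=O
Why: Ozonolysis with reductive work-up; the electron-rich trisubstituted olefin should react well before the vinyl group on the quaternary silyloxy carbon.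

**Step 3**
Reactants: 3 (4S)-4-methyl-4-(triethylsilyloxy)hex-5-enal; 4 methyl propiolate
Product: 5 methyl (4S,7S)-4-hydroxy-7-methyl-7-(triethylsilyloxy)non-8-en-2-ynoate
Conditions: Me2Zn, ProPhenol ligand (20 mol %, enantiomer chosen for the 4S carbinol), Ph3PO, PhMe, 4 °C
Reagents that add atoms: methyl propiolate, C#CC(=O)OC
Why: Zinc–ProPhenol-catalysed enantioselective alkynylation of an aliphatic aldehyde; the ligand alone sets C3 (target numbering), since C10 is too remote to interfere.

**Step 4**
Reactants: 5 methyl (4S,7S)-4-hydroxy-7-methyl-7-(triethylsilyloxy)non-8-en-2-ynoate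
Product: 6 (5S)-4-methyl-5-[(3S)-3-methyl-3-(triethylsilyloxy)pent-4-enyl]furan-2(5H)-one
Conditions: Me2CuLi (from CuI, MeLi), THF, −78 °C; AcOH, −78 °C to rt
Reagents that add atoms: lithium dimethylcuprate, [Li+].C[Cu-]C
Why: syn-Carbocupration of the ynoate places C15 on C4 cis to the new C5–H; the (Z)-4-hydroxy-enoate lactonizes on work-up, which locks the Z geometry in the butenolide.

**Step 5**
Reactants: 6 (5S)-4-methyl-5-[(3S)-3-methyl-3-(triethylsilyloxy)pent-4-enyl]furan-2(5H)-one
Product: 8 (5S)-4-methyl-5-[(3S)-3-methyl-3-(triethylsilyloxy)pent-4-enyl]-2-(triethylsilyloxy)-2,5-dihydrofuran (both acetal epimers), via lactol 7 (not isolated)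
Conditions: iBu2AlH, CH2Cl2, −78 °C; then pyridine, Et3SiOTf, −78 to 0 °C
Reagents that add atoms: triethylsilyl triflate, CC[Si](CC)(CC)OS(=O)(=O)C(F)(F)F
Why: Half-reduction of the lactone and silylation of the aluminium lactolate in the same flask; the O-silyl lactol survives base, hydride and palladium and is later cleaved at silicon, not through an oxocarbenium ion.

**Step 6**
Reactants: 8 silyl lactol (as above)
Product: 9 (3S)-3-methyl-5-[(2S)-3-methyl-5-(triethylsilyloxy)-2,5-dihydrofuran-2-yl]-3-(triethylsilyloxy)pentan-1-ol
Conditions: 9-BBN, THF, 0 °C to rt; H2O2, aq. NaOH, 0 °C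
Reagents that add atoms: hydrogen peroxide, OO
Why: Anti-Markovnikov hydroboration–oxidation; 9-BBN should take the monosubstituted vinyl group and leave the trisubstituted ring olefin.

**Step 7**
Reactants: 9 primary alcohol (as above)
Product: 10 (3S)-3-methyl-5-[(2S)-3-methyl-5-(triethylsilyloxy)-2,5-dihydrofuran-2-yl]-3-(triethylsilyloxy)pentanal
Conditions: Dess–Martin periodinane, NaHCO3, CH2Cl2, 0 °C to rt
Reagents that add atoms: none
Why: Buffered Dess–Martin oxidation; neutral conditions spare the silyl acetal, and the aldehyde has no α-stereocentre to lose.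

**Step 8**
Reactants: 10 aldehyde (as above); 4 methyl propiolate
Product: 11 methyl (4R,6S)-4-hydroxy-6-methyl-8-[(2S)-3-methyl-5-(triethylsilyloxy)-2,5-dihydrofuran-2-yl]-6-(triethylsilyloxy)oct-2-ynoate
Conditions: Me2Zn, ProPhenol ligand (20 mol %, enantiomer opposite to step 3), Ph3PO, PhMe, 4 °C
Reagents that add atoms: methyl propiolate, C#CC(=O)OC
Why: Second zinc–ProPhenol alkynylation; reagent control sets C8 as R and brings C7, C11 and C12.

**Step 9**
Reactants: 11 γ-hydroxy ynoate (as above)
Product: 12 methyl (2Z,4R,6S)-4-hydroxy-2-iodo-6-methyl-8-[(2S)-3-methyl-5-(triethylsilyloxy)-2,5-dihydrofuran-2-yl]-6-(triethylsilyloxy)oct-2-enoate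
Conditions: NaAlH2(OCH2CH2OMe)2, THF, −78 °C; then I2, −78 °C
Reagents that add atoms: iodine, II
Why: Hydroxyl-directed trans-hydroalumination: the O8-bound aluminate delivers hydride to C7 and leaves aluminium on C11 cis to C8 in a five-membered chelate; iodinolysis with retention gives the iodide with C8 trans to the ester.

**Step 10**
Reactants: 12 iodo enoate (as above); 13 tiglic acid
Product: 14 methyl (2Z,4R,6S)-2-iodo-6-methyl-4-[(E)-2-methylbut-2-enoyloxy]-8-[(2S)-3-methyl-5-(triethylsilyloxy)-2,5-dihydrofuran-2-yl]-6-(triethylsilyloxy)oct-2-enoate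
Conditions: DCC, DMAP, CH2Cl2, 0 °C to rt
Reagents that add atoms: tiglic acid, C/C=C(\C)C(=O)O
Why: Steglich esterification of the only free hydroxyl; the target's ester is installed now so that it is the non-chelating C8 substituent in the key step.

**Step 11**
Reactants: 14 tiglate iodide (as above); 15 (tributylstannyl)methanol
Product: 16 methyl (2E,4R,6S)-2-(hydroxymethyl)-6-methyl-4-[(E)-2-methylbut-2-enoyloxy]-8-[(2S)-3-methyl-5-(triethylsilyloxy)-2,5-dihydrofuran-2-yl]-6-(triethylsilyloxy)oct-2-enoate
Conditions: Pd2(dba)3 (2.5 mol %), AsPh3, CuI, DMF, 40 °C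
Reagents that add atoms: (tributylstannyl)methanol, CCCC[Sn](CCCC)(CCCC)CO
Why: Stille hydroxymethylation of an α-iodo enoate with retention of geometry brings C13; oxidative addition to the C–I bond should be far faster than ionization of the electron-poor allylic tiglate.

**Step 12**
Reactants: 16 allylic alcohol (as above)
Product: 17 methyl (2Z,4R,6S)-2-(bromomethyl)-6-methyl-4-[(E)-2-methylbut-2-enoyloxy]-8-[(2S)-3-methyl-5-(triethylsilyloxy)-2,5-dihydrofuran-2-yl]-6-(triethylsilyloxy)oct-2-enoate
Conditions: CBr4, PPh3, 2,6-lutidine, CH2Cl2, 0 °C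
Reagents that add atoms: carbon tetrabromide, BrC(Br)(Br)Br
Why: Appel bromination of the primary allylic alcohol; the lutidine buffer protects the silyl acetal, and the isomer with C8 trans to the ester is also the thermodynamic one.

**Step 13**
Reactants: 17 allylic bromide (as above)
Product: 18 methyl (2Z,4R,6S)-2-(bromomethyl)-8-[(2S)-5-hydroxy-3-methyl-2,5-dihydrofuran-2-yl]-6-methyl-4-[(E)-2-methylbut-2-enoyloxy]-6-(triethylsilyloxy)oct-2-enoate (lactol, both C6 epimers)
Conditions: AcOH/THF/H2O (3:1:1), 0 °C to rt
Reagents that add atoms: none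
Why: Acid hydrolysis of the O-silyl hemiacetal at silicon, much faster than that of the tertiary silyl ether; no oxocarbenium ion is needed, which keeps the lactol from aromatizing to a furan.

**Step 14**
Reactants: 18 lactol bromide (as above)
Product: 21 10-O-triethylsilyl ether of the target (3S,6R,7S,8R,10S; cis-fused α-methylene lactone), via hydroxy enal 19 (not isolated), via hydroxy ester 20 (not isolated)
Conditions: CrCl2 (6 equiv), THF/DMF, slow addition of 18 to a final 2 mM, rt
Reagents that add atoms: none
Why: Two equivalents of CrCl2 reduce the C13–Br bond to a 2-(methoxycarbonyl)allylchromium in which C8 stays trans to the ester, while lactol 18 is in equilibrium with its open (Z)-4-hydroxy-enal tautomer 19. The allylchromium adds through its γ-carbon C7 to the C6 aldehyde in a closed six-membered chair transition state (Nozaki–Hiyama allylation in Barbier mode), and the C6 chromium alkoxide of 20 then displaces methoxide from the C12 ester. The closest known reaction type is the CrCl2-mediated cyclization of ω-formyl 2-(bromomethyl)alk-2-enoates to α-methylene-γ-lactones fused to ten- to fourteen-membered carbocycles. The ten-membered ring closes by intramolecular carbonyl allylation (C6–C7 bond, with the chromium-containing transition-state ring outside the new carbocycle); the lactone closes by 5-exo-trig acyl substitution. C6 and C7 are set together: C8 sits pseudo-axial (cis to CH2Cr) and the C5 alkenyl group pseudo-equatorial, which gives the syn adduct and hence the cis-fused lactone. The sense at C7 is set by C8: with C8–H eclipsing the C7=C11 bond (A(1,3) strain), C6 bonds to the face anti to the tigloyloxy group, which is also the face that the tether through C9 can reach. The step needs γ- over α-attack (normal for ester-substituted allylchromium reagents), ring closure over oligomerization (slow addition, high dilution) and retention of the Z olefin (held in the lactol ring until the aldehyde is consumed). The tiglate, the tertiary silyl ether and the free C3 hydroxyl should be inert to the allylchromium reagent.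

**Step 15**
Reactants: 21 10-O-triethylsilyl ether of the target
Product: 22 target
Conditions: HF·pyridine, pyridine, THF, 0 °C to rt
Reagents that add atoms: none
Why: Buffered fluoride desilylation of the tertiary silyl ether; these conditions should leave the exocyclic enoate, the tiglate and the allylic alcohol untouched.

## Compound list

1 | (S)-(+)-linalool, (3S)-3,7-dimethylocta-1,6-dien-3-ol | CC(C)=CCC[C@](C)(O)C=C | starting material
2 | (3S)-3,7-dimethyl-3-(triethylsilyloxy)octa-1,6-diene | CC(C)=CCC[C@](C)(O[Si](CC)(CC)CC)C=C | intermediate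
3 | (4S)-4-methyl-4-(triethylsilyloxy)hex-5-enal | O=CCC[C@](C)(O[Si](CC)(CC)CC)C=C | intermediate
4 | methyl propiolate | C#CC(=O)OC | starting material
5 | methyl (4S,7S)-4-hydroxy-7-methyl-7-(triethylsilyloxy)non-8-en-2-ynoate | COC(=O)C#C[C@@H](O)CC[C@](C)(O[Si](CC)(CC)CC)C=C | intermediate
6 | (5S)-4-methyl-5-[(3S)-3-methyl-3-(triethylsilyloxy)pent-4-enyl]furan-2(5H)-one | CC1=CC(=O)O[C@H]1CC[C@](C)(O[Si](CC)(CC)CC)C=C | intermediate
7 | (5S)-4-methyl-5-[(3S)-3-methyl-3-(triethylsilyloxy)pent-4-enyl]-2,5-dihydrofuran-2-ol, both C2 epimers | CC1=CC(O)O[C@H]1CC[C@](C)(O[Si](CC)(CC)CC)C=C | intermediate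
8 | O-triethylsilyl ether of lactol 7, both acetal epimers | CC1=CC(O[Si](CC)(CC)CC)O[C@H]1CC[C@](C)(O[Si](CC)(CC)CC)C=C | intermediate
9 | (3S)-3-methyl-5-[(2S)-3-methyl-5-(triethylsilyloxy)-2,5-dihydrofuran-2-yl]-3-(triethylsilyloxy)pentan-1-ol | CC1=CC(O[Si](CC)(CC)CC)O[C@H]1CC[C@](C)(O[Si](CC)(CC)CC)CCO | intermediate
10 | (3S)-3-methyl-5-[(2S)-3-methyl-5-(triethylsilyloxy)-2,5-dihydrofuran-2-yl]-3-(triethylsilyloxy)pentanal | CC1=CC(O[Si](CC)(CC)CC)O[C@H]1CC[C@](C)(O[Si](CC)(CC)CC)CC=O | intermediate
11 | methyl (4R,6S)-4-hydroxy-6-methyl-8-[(2S)-3-methyl-5-(triethylsilyloxy)-2,5-dihydrofuran-2-yl]-6-(triethylsilyloxy)oct-2-ynoate | CC1=CC(O[Si](CC)(CC)CC)O[C@H]1CC[C@](C)(O[Si](CC)(CC)CC)C[C@@H](O)C#CC(=O)OC | intermediate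
12 | methyl (2Z,4R,6S)-4-hydroxy-2-iodo-6-methyl-8-[(2S)-3-methyl-5-(triethylsilyloxy)-2,5-dihydrofuran-2-yl]-6-(triethylsilyloxy)oct-2-enoate | CC1=CC(O[Si](CC)(CC)CC)O[C@H]1CC[C@](C)(O[Si](CC)(CC)CC)C[C@@H](O)/C=C(\I)C(=O)OC | intermediate
13 | tiglic acid, (E)-2-methylbut-2-enoic acid | C/C=C(\C)C(=O)O | starting material
14 | 4-O-tigloyl ester of 12 | CC1=CC(O[Si](CC)(CC)CC)O[C@H]1CC[C@](C)(O[Si](CC)(CC)CC)C[C@@H](OC(=O)/C(C)=C/C)/C=C(\I)C(=O)OC | intermediate
15 | (tributylstannyl)methanol | CCCC[Sn](CCCC)(CCCC)CO | starting material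
16 | methyl (2E,4R,6S)-2-(hydroxymethyl)-6-methyl-4-(tigloyloxy)-8-[(2S)-3-methyl-5-(triethylsilyloxy)-2,5-dihydrofuran-2-yl]-6-(triethylsilyloxy)oct-2-enoate | CC1=CC(O[Si](CC)(CC)CC)O[C@H]1CC[C@](C)(O[Si](CC)(CC)CC)C[C@@H](OC(=O)/C(C)=C/C)/C=C(\CO)C(=O)OC | intermediate
17 | methyl (2Z,4R,6S)-2-(bromomethyl)-6-methyl-4-(tigloyloxy)-8-[(2S)-3-methyl-5-(triethylsilyloxy)-2,5-dihydrofuran-2-yl]-6-(triethylsilyloxy)oct-2-enoate | CC1=CC(O[Si](CC)(CC)CC)O[C@H]1CC[C@](C)(O[Si](CC)(CC)CC)C[C@@H](OC(=O)/C(C)=C/C)/C=C(\CBr)C(=O)OC | intermediate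
18 | methyl (2Z,4R,6S)-2-(bromomethyl)-8-[(2S)-5-hydroxy-3-methyl-2,5-dihydrofuran-2-yl]-6-methyl-4-(tigloyloxy)-6-(triethylsilyloxy)oct-2-enoate, both lactol epimers | CC1=CC(O)O[C@H]1CC[C@](C)(O[Si](CC)(CC)CC)C[C@@H](OC(=O)/C(C)=C/C)/C=C(\CBr)C(=O)OC | intermediate
19 | open (Z)-4-hydroxy-3-methyl-2-enal tautomer of 18 (C6 aldehyde, free C3 hydroxyl) | O=C/C=C(/C)[C@@H](O)CC[C@](C)(O[Si](CC)(CC)CC)C[C@@H](OC(=O)/C(C)=C/C)/C=C(\CBr)C(=O)OC | intermediate
20 | ten-membered seco-lactone: methyl 2-[(4Z)-2,5-dihydroxy-4,8-dimethyl-10-(tigloyloxy)-8-(triethylsilyloxy)cyclodec-3-enyl]acrylate, ring configurations as in 22 | COC(=O)C(=C)[C@@H]1[C@H](O)/C=C(/C)[C@@H](O)CC[C@](C)(O[Si](CC)(CC)CC)C[C@H]1OC(=O)/C(C)=C/C | intermediate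
21 | 10-O-triethylsilyl ether of 22 | C=C1C(=O)O[C@@H]2/C=C(/C)[C@@H](O)CC[C@](C)(O[Si](CC)(CC)CC)C[C@@H](OC(=O)/C(C)=C/C)[C@H]12 | intermediate
22 | target (3S,6R,7S,8R,10S,4Z)-3,10-dihydroxy-8-(tigloyloxy)germacra-4,11(13)-dien-6,12-olide | C=C1C(=O)O[C@@H]2/C=C(/C)[C@@H](O)CC[C@](C)(O)C[C@@H](OC(=O)/C(C)=C/C)[C@H]12 | target

## Step count and least certain steps

Total step count: 15. Longest linear sequence: 15 steps (1 to 22); the route is linear, with 4, 13 and 15 as added building blocks.

**Step 14 (key step).** The ring closure may lose to intermolecular allylation or to protonation of the allylchromium, because the aldehyde is present only as the minor open tautomer of the lactol. The lactol may also dehydrate to a furan under chromium Lewis acidity, and facial selectivity at C7 may fall if the tiglate carbonyl coordinates chromium. The fallback replaces the reductive metal allylation by an allylboration and sets out from 16. Methyl chloroformate and pyridine give the allylic methyl carbonate F1. Palladium-catalysed borylation (B2pin2, Pd2(dba)3, DMSO) gives the 2-(methoxycarbonyl)allylboronate F2. Acetic acid/THF/water frees the lactol boronate F3, which is shelf-stable towards the lactol. Heating F3 in toluene at high dilution, with Sc(OTf)3 as catalyst if needed, should close the ring through the same chair transition state without any reductant and lactonize, returning to the route at 21.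

**Step 9.** The hydride may add without hydroxyl direction or reduce the ester, and the aluminium intermediate may lose its geometry as an allenolate before iodinolysis. The fallback builds the allyl bromide arm by olefin metathesis and sets out from 10. Catalytic enantioselective addition of divinylzinc (amino-alcohol ligand) gives the (R)-allylic alcohol F4. Steglich esterification with 13 gives the tiglate F5. Cross-metathesis of F5 with methyl 2-(bromomethyl)acrylate (second-generation Hoveyda–Grubbs catalyst) returns to the route at 17 and bypasses steps 10–12.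

**Step 11.** Zerovalent palladium may ionize the allylic tiglate, or transmetalation of the hydroxymethyl group may be too slow, leading to protodeiodination. The fallback avoids palladium and sets out from 14. Iodine–magnesium exchange with iPrMgCl·LiCl at −78 °C gives the alkenylmagnesium chloride F6, which is trapped with monomeric formaldehyde to return to the route at 16.

**Step 8 (and, in the same way, step 3).** Enantioselectivity may be insufficient with a β-branched aliphatic aldehyde, which would show up as a C8 epimer mixture. The fallback separates bond formation from stereocontrol and sets out from 10. The lithium acetylide of 4 (LiHMDS, −78 °C) adds to give 11 together with its C8 epimer F7. Dess–Martin oxidation of the mixture gives the ynone F8, and reduction with (R)-Alpine-Borane under reagent control returns to the route at 11.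

## Further compounds

F1 | step 14 | allylic methyl carbonate of 16 | CC1=CC(O[Si](CC)(CC)CC)O[C@H]1CC[C@](C)(O[Si](CC)(CC)CC)C[C@@H](OC(=O)/C(C)=C/C)/C=C(\COC(=O)OC)C(=O)OC
F2 | step 14 | 2-(methoxycarbonyl)allyl pinacolboronate corresponding to 17 | CC1=CC(O[Si](CC)(CC)CC)O[C@H]1CC[C@](C)(O[Si](CC)(CC)CC)C[C@@H](OC(=O)/C(C)=C/C)/C=C(\CB1OC(C)(C)C(C)(C)O1)C(=O)OC
F3 | step 14 | lactol boronate (anomeric silyl group of F2 removed) | CC1=CC(O)O[C@H]1CC[C@](C)(O[Si](CC)(CC)CC)C[C@@H](OC(=O)/C(C)=C/C)/C=C(\CB1OC(C)(C)C(C)(C)O1)C(=O)OC
F4 | step 9 | (3R,5S)-5-methyl-7-[(2S)-3-methyl-5-(triethylsilyloxy)-2,5-dihydrofuran-2-yl]-5-(triethylsilyloxy)hept-1-en-3-ol | CC1=CC(O[Si](CC)(CC)CC)O[C@H]1CC[C@](C)(O[Si](CC)(CC)CC)C[C@@H](O)C=C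
F5 | step 9 | tiglate of F4 | CC1=CC(O[Si](CC)(CC)CC)O[C@H]1CC[C@](C)(O[Si](CC)(CC)CC)C[C@@H](OC(=O)/C(C)=C/C)C=C
F6 | step 11 | alkenylmagnesium chloride from 14 (Mg in place of I) | CC1=CC(O[Si](CC)(CC)CC)O[C@H]1CC[C@](C)(O[Si](CC)(CC)CC)C[C@@H](OC(=O)/C(C)=C/C)/C=C(\[Mg]Cl)C(=O)OC
F7 | step 8 | C8 epimer of 11 (4S carbinol) | CC1=CC(O[Si](CC)(CC)CC)O[C@H]1CC[C@](C)(O[Si](CC)(CC)CC)C[C@H](O)C#CC(=O)OC
F8 | step 8 | ynone, methyl (6S)-6-methyl-8-[(2S)-3-methyl-5-(triethylsilyloxy)-2,5-dihydrofuran-2-yl]-4-oxo-6-(triethylsilyloxy)oct-2-ynoate | CC1=CC(O[Si](CC)(CC)CC)O[C@H]1CC[C@](C)(O[Si](CC)(CC)CC)CC(=O)C#CC(=O)OC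
A1 | alternative 1 | C4–C5 seco diene with the cis lactone in place (C3 isopropenyl carbinol, C6 vinyl) | C=C1C(=O)O[C@H](C=C)[C@@H]1[C@H](OC(=O)/C(C)=C/C)C[C@@](C)(O)CC[C@H](O)C(C)=C
A2 | alternative 2 | cis-1-vinyl-2-[(E)-1-(4-methoxybenzyloxy)prop-1-en-2-yl]cyclohexanol with C6 and C8 silyl ethers and a C7 2-(silyloxy)ethyl group | O[C@@]1(C=C)C[C@@H](O[Si](C)(C)C(C)(C)C)[C@H](CCO[Si](C)(C)C(C)(C)C)[C@H](O[Si](C)(C)C(C)(C)C)[C@@H]1/C(C)=C/OCc1ccc(OC)cc1
A3 | alternative 2 | (Z)-cyclodec-4-en-10-one from A2 (C10 ketone, C3 benzylic ether) | O=C1CC[C@H](OCc2ccc(OC)cc2)/C(C)=C\[C@@H](O[Si](C)(C)C(C)(C)C)[C@@H](CCO[Si](C)(C)C(C)(C)C)[C@H](O[Si](C)(C)C(C)(C)C)C1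
A4 | alternative 3 | C3–C4 seco compound: C3 aldehyde and (Z)-C4 iodoalkene on the cis lactone | C=C1C(=O)O[C@H](/C=C(/C)I)[C@@H]1[C@H](OC(=O)/C(C)=C/C)C[C@@](C)(O)CCC=O
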